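**Assumptions (one line each).** The target is read as (2S)-3',4',7-trihydroxyflavan-(4α→8)-(+)-catechin: upper flavan 2S,4S (2,4-cis), lower unit 2R,3S, which is commercial (+)-catechin. The (R)-t-BuPyOX ligand in step 4 is chosen on the recalled correlation that the (S)-ligand gives (R)-flavanones; confirm by chiral HPLC and optical rotation before going on.

**Retrosynthetic overview**
1. Target 12 ⇐ octa-O-benzyl flav-3-ene 11: one H2/Pd(OH)2 step saturates C3=C4 from the face opposite the C2 aryl (2,4-cis, 4S) and removes all eight benzyl ethers.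
2. 11 ⇐ interflavan C4–C8 bond by Pd-catalysed carbene coupling: the C4 ketone carbon of flavanone 8 is turned into a carbon nucleophile (N-tosylhydrazone → diazo) and joined to aryl bromide 4, so a C=O carbon and a C–Br carbon are united.
3. 8 ⇐ 7-benzyloxychromone 6 + arylboronic acid 7 by enantioselective conjugate arylation (sets 2S).
4. 4 ⇐ (+)-catechin 1 (chiral pool) by per-benzylation and C8 bromination.
5. No ring is built: rings A and C of the upper unit come with the chromone, ring B with 7, and the three lower rings with catechin; ring C is only saturated at the end.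

**Step 1**
Reactants: 1 (+)-catechin
Product: 3 penta-O-benzyl-(+)-catechin (benzyl ethers on O3 O5 O7 O3' O4'), via tetra-O-benzylcatechin 2 (not isolated)
Conditions: BnBr (4.4 equiv), K2CO3, DMF, 0 °C to rt, 24 h; filter under N2; then NaH (1.5 equiv), BnBr (1.3 equiv), 0 °C to rt
Reagents that add atoms: benzyl bromide, BrCc1ccccc1
Why: Williamson ether synthesis in two stages, the four phenols under K2CO3 (conditions that do not epimerise C2 of catechin) and then the secondary 3-alkoxide with NaH, so both stereocentres of the chiral pool are carried through untouched.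

**Step 2**
Reactants: 3 penta-O-benzyl-(+)-catechin
Product: 4 8-bromo-penta-O-benzyl-(+)-catechin
Conditions: NBS (1.05 equiv), CH2Cl2, −78 °C to rt
Reagents that add atoms: N-bromosuccinimide, O=C1CCC(=O)N1Br
Why: Electrophilic aromatic bromination of the 5,7-dialkoxy ring A, which for benzylated flavan-3-ols goes selectively to C8 with one equivalent of NBS at low temperature and fixes the later linkage as 4→8 rather than 4→6.

**Step 3**
Reactants: 5 7-hydroxy-4H-chromen-4-one
Product: 6 7-(benzyloxy)-4H-chromen-4-one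
Conditions: BnBr (1.1 equiv), K2CO3, acetone, reflux
Reagents that add atoms: benzyl bromide, BrCc1ccccc1
Why: Williamson ether synthesis on the acidic 7-phenol, which protects it and keeps the chromone a good conjugate acceptor.

**Step 4**
Reactants: 6 7-(benzyloxy)-4H-chromen-4-one; 7 [3,4-bis(benzyloxy)phenyl]boronic acid (2 equiv)
Product: 8 (2S)-7-(benzyloxy)-2-[3,4-bis(benzyloxy)phenyl]chroman-4-one
Conditions: Pd(OCOCF3)2 (5 mol %), (R)-t-BuPyOX (6 mol %), NH4PF6 (30 mol %), H2O (5 equiv), ClCH2CH2Cl, 60 °C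
Reagents that add atoms: none
Why: Pd-catalysed asymmetric conjugate addition of an arylboronic acid to a chromone (Hayashi–Miyaura-type 1,4-arylation), in which the cationic aryl-palladium–PyOX complex inserts C2=C3 on one enantiotopic face to set C2 as S and water protonates the Pd enolate; any minor 2R material becomes a separable diastereomer after step 5.

**Step 5**
Reactants: 8 (2S)-7-(benzyloxy)-2-[3,4-bis(benzyloxy)phenyl]chroman-4-one (1.1 equiv); 4 8-bromo-penta-O-benzyl-(+)-catechin (1.0 equiv)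
Product: 11 octa-O-benzyl (2S)-4-(catechin-8-yl)flav-3-ene, via tosylhydrazone 9 (not isolated), via diazoflavan 10 (not isolated)
Conditions: TsNHNH2 (1.15 equiv), 1,4-dioxane, 70 °C, 2 h; then 4, Pd2(dba)3 (2.5 mol %), XPhos (10 mol %), LiOtBu (2.4 equiv), 100 °C
Reagents that add atoms: p-toluenesulfonyl hydrazide, NNS(=O)(=O)c1ccc(C)cc1 (its atoms are in 9 and 10 only and are lost before 11)
Why: Barluenga-type Pd-catalysed cross-coupling of an N-tosylhydrazone with an aryl bromide, in which the hydrazone salt releases diazo compound 10 (Bamford–Stevens), its nucleophilic diazo carbon (the former C4 carbonyl carbon) attacks the arylpalladium bromide formed from 4 to give a Pd carbene, and aryl migration followed by β-hydride elimination toward C3 gives the 4-aryl-2H-chromene with C2 untouched and no new stereocentre.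

**Step 6**
Reactants: 11 octa-O-benzyl (2S)-4-(catechin-8-yl)flav-3-ene
Product: 12 (2S)-3',4',7-trihydroxyflavan-(4α→8)-(+)-catechin (target)
Conditions: H2 (4 bar), 20 % Pd(OH)2/C, THF/MeOH/H2O (20:10:1), rt; Sephadex LH-20 then preparative reversed-phase HPLC
Reagents that add atoms: none
Why: Heterogeneous syn-hydrogenation of the trisubstituted C3=C4 styrene-type alkene from the face opposite the C2 aryl places the new H4 cis to H2 and so sets C4 as S (2,4-cis, 4α), while O-benzyl hydrogenolysis frees all eight hydroxyls in the same operation.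

**Compound list**
1 | (+)-catechin, (2R,3S)-2-(3,4-dihydroxyphenyl)chroman-3,5,7-triol | Oc1cc(O)c2c(c1)O[C@H](c1ccc(O)c(O)c1)[C@@H](O)C2 | starting material
2 | 5,7,3',4'-tetra-O-benzyl-(+)-catechin, (2R,3S), 3-OH free | c1ccccc1COc1cc(OCc2ccccc2)c2c(c1)O[C@H](c1ccc(OCc3ccccc3)c(OCc3ccccc3)c1)[C@@H](O)C2 | intermediate (not isolated)
3 | 3,5,7,3',4'-penta-O-benzyl-(+)-catechin, (2R,3S) | c1ccccc1COc1cc(OCc2ccccc2)c2c(c1)O[C@H](c1ccc(OCc3ccccc3)c(OCc3ccccc3)c1)[C@@H](OCc1ccccc1)C2 | intermediate
4 | 8-bromo-3,5,7,3',4'-penta-O-benzyl-(+)-catechin, (2R,3S) | c1ccccc1COc1cc(OCc2ccccc2)c2c(c1Br)O[C@H](c1ccc(OCc3ccccc3)c(OCc3ccccc3)c1)[C@@H](OCc1ccccc1)C2 | intermediate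
5 | 7-hydroxy-4H-chromen-4-one (7-hydroxychromone) | O=c1ccoc2cc(O)ccc12 | starting material
6 | 7-(benzyloxy)-4H-chromen-4-one | O=c1ccoc2cc(OCc3ccccc3)ccc12 | intermediate
7 | [3,4-bis(benzyloxy)phenyl]boronic acid | OB(O)c1ccc(OCc2ccccc2)c(OCc2ccccc2)c1 | starting material
8 | (2S)-7-(benzyloxy)-2-[3,4-bis(benzyloxy)phenyl]chroman-4-one (tri-O-benzyl (S)-butin) | c1ccccc1COc1ccc2c(c1)O[C@H](c1ccc(OCc3ccccc3)c(OCc3ccccc3)c1)CC2=O | intermediate
9 | N-tosylhydrazone of 8 (2S; C=N geometry not defined) | c1ccccc1COc1ccc2c(c1)O[C@H](c1ccc(OCc3ccccc3)c(OCc3ccccc3)c1)CC2=NNS(=O)(=O)c1ccc(C)cc1 | intermediate (not isolated)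
10 | (2S)-7-(benzyloxy)-2-[3,4-bis(benzyloxy)phenyl]-4-diazochroman | c1ccccc1COc1ccc2c(c1)O[C@H](c1ccc(OCc3ccccc3)c(OCc3ccccc3)c1)CC2=[N+]=[N-] | intermediate (not isolated)
11 | (2S)-7-(benzyloxy)-2-[3,4-bis(benzyloxy)phenyl]-4-[(2R,3S)-3,5,7-tris(benzyloxy)-2-[3,4-bis(benzyloxy)phenyl]chroman-8-yl]-2H-chromene | c1ccccc1COc1ccc2c(c1)O[C@H](c1ccc(OCc3ccccc3)c(OCc3ccccc3)c1)C=C2c1c(OCc2ccccc2)cc(OCc2ccccc2)c2c1O[C@H](c1ccc(OCc3ccccc3)c(OCc3ccccc3)c1)[C@@H](OCc1ccccc1)C2 | intermediate
12 | (2S,4S)-3',4',7-trihydroxyflavan-(4α→8)-(2R,3S)-catechin, CNP0227165.3 | Oc1ccc2c(c1)O[C@H](c1ccc(O)c(O)c1)C[C@@H]2c1c(O)cc(O)c2c1O[C@H](c1ccc(O)c(O)c1)[C@@H](O)C2 | target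

**Totals.** Total step count: 6. Longest linear sequence: 4 steps (5 → 6 → 8 → 11 → 12; the catechin branch 1 → 3 → 4 → 11 → 12 is equally long).

**Three steps most likely to fail, with fallbacks**

Step 5 is the riskiest. Bromide 4 is electron-rich and flanked by two ortho oxygens, the carbene insertion builds a very crowded diaryl carbon, and hot LiOtBu could erode C2 of 8 or 11; a first adjustment would be Cs2CO3 as base. The fallback sets out from 4 and 8 and comes back at 11. Bromine–lithium exchange on 4 (n-BuLi, THF, −78 °C) and transmetalation with anhydrous CeCl3 give an arylcerium reagent that adds 1,2 to the C4 ketone of 8 without enolisation or ring opening, giving the tertiary alcohol octa-O-benzyl 4-(catechin-8-yl)flavan-4-ol F1 as a mixture of C4 epimers. Both epimers dehydrate through the doubly benzylic cation (catalytic p-TsOH, toluene, rt) to 11.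

Step 6 may give an unsatisfactory cis:trans ratio on the hindered alkene, stall after debenzylation, or cleave the allylic C2–O bond. The fallback sets out from 11 and comes back at 12. Ionic hydrogenation (Et3SiH, CF3CO2H, CH2Cl2, −40 to 0 °C) protonates C3 and delivers hydride axially to the diaryl-stabilised C4 cation, trans to the C2 aryl, giving the 2,4-cis octa-O-benzyl ether of the target F2. Hydrogenolysis of F2 (H2, Pd(OH)2/C, THF/MeOH) then gives 12.

Step 4 may give low conversion or low ee with the electron-rich 7-alkoxychromone, and the ligand sense is assumed. The fallback sets out from 6 and 7 and comes back at 8. Racemic conjugate arylation (Pd(OCOCF3)2, 2,2'-bipyridine, NH4PF6, H2O, ClCH2CH2Cl, 60 °C) gives racemic 7-(benzyloxy)-2-[3,4-bis(benzyloxy)phenyl]chroman-4-one F3. Kinetic resolution by Noyori asymmetric transfer hydrogenation ([RuCl(p-cymene)((R,R)-TsDPEN)], HCO2H/Et3N, EtOAc, rt, about 55 % conversion) is expected to reduce the 2R ketone to the cis alcohol (2R,4R)-7-(benzyloxy)-2-[3,4-bis(benzyloxy)phenyl]chroman-4-ol F4, which is removed by chromatography, leaving (2S)-8.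

**Further compounds**
F1 | step 5 | octa-O-benzyl 4-(catechin-8-yl)flavan-4-ol, (2S) upper unit, (2R,3S) lower unit, C4 carbinol centre as epimer mixture | c1ccccc1COc1ccc2c(c1)O[C@H](c1ccc(OCc3ccccc3)c(OCc3ccccc3)c1)CC2(O)c1c(OCc2ccccc2)cc(OCc2ccccc2)c2c1O[C@H](c1ccc(OCc3ccccc3)c(OCc3ccccc3)c1)[C@@H](OCc1ccccc1)C2
F2 | step 6 | octa-O-benzyl ether of the target, (2S,4S) upper unit, (2R,3S) lower unit | c1ccccc1COc1ccc2c(c1)O[C@H](c1ccc(OCc3ccccc3)c(OCc3ccccc3)c1)C[C@@H]2c1c(OCc2ccccc2)cc(OCc2ccccc2)c2c1O[C@H](c1ccc(OCc3ccccc3)c(OCc3ccccc3)c1)[C@@H](OCc1ccccc1)C2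
F3 | step 4 | racemic 7-(benzyloxy)-2-[3,4-bis(benzyloxy)phenyl]chroman-4-one | O=C1CC(c2ccc(OCc3ccccc3)c(OCc3ccccc3)c2)Oc2cc(OCc3ccccc3)ccc12
F4 | step 4 | (2R,4R)-7-(benzyloxy)-2-[3,4-bis(benzyloxy)phenyl]chroman-4-ol (2,4-cis) | c1ccccc1COc1ccc2c(c1)O[C@@H](c1ccc(OCc3ccccc3)c(OCc3ccccc3)c1)C[C@H]2O
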